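**Retrosynthetic overview**

1. Numbering: the arene is C1–C6 (C1 carries C7H2–O, C3 the phenol oxygen, C4 carries C8). The feature the strategy rests on is the terminal 2,2-disubstituted oxirane (C8, O, C9): quaternary C8 bears aryl C4 and C10H2–OAc, and C9 is an unsubstituted CH2.
2. Key disconnection: C8–C9 and O–C9, by asymmetric methylene transfer from a sulfur ylide to the aryl ketone C4–C8(=O)–C10 (compound 11).
3. Ketone 11 is cut at C4–C8: an aryllithium from bromide 4 is acylated by the Weinreb amide of PMB-protected glycolic acid (8).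
4. The three esters are traced back to orthogonal ethers (C7–OTBS, C10–OPMB, phenol O-allyl). They are exchanged for esters after the key step in the order C7, C10, phenol, so the base-labile aryl angelate comes last.
5. Ring order: the benzene ring is bought; the oxirane is the only ring formed (step 6).

Key step: step 6

Assumption: by analogy with aryl methyl ketones, with the aryl group as the large substituent, the catalyst from (R)-BINOL is taken to give the (R)-oxirane; if the sense proves opposite, the catalyst from (S)-BINOL is used in the same step.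

**Route**

Step 1
Reactants: 1 methyl 4-bromo-3-hydroxybenzoate
Product: 2 methyl 3-(allyloxy)-4-bromobenzoate
Conditions: allyl bromide, K2CO3, DMF, rt
Reagents that add atoms: allyl bromide, C=CCBr
Why: Williamson O-alkylation of the phenoxide by SN2 on allyl bromide; the methyl ester and the aryl bromide are inert to K2CO3 in DMF.

Step 2
Reactants: 2 methyl 3-(allyloxy)-4-bromobenzoate
Product: 3 [3-(allyloxy)-4-bromophenyl]methanol
Conditions: i-Bu2AlH (2.5 equiv), CH2Cl2, −78 → 0 °C; aq. potassium sodium tartrate (KNaC4H4O6)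
Reagents that add atoms: none
Why: Hydride reduction of the ester by i-Bu2AlH should stop at the benzylic alcohol and leave the aryl bromide and the allyl ether untouched at low temperature.

Step 3
Reactants: 3 [3-(allyloxy)-4-bromophenyl]methanol
Product: 4 {[3-(allyloxy)-4-bromobenzyl]oxy}(tert-butyl)dimethylsilane
Conditions: TBSCl, imidazole, DMF, rt
Reagents that add atoms: tert-butyldimethylsilyl chloride, CC(C)(C)[Si](C)(C)Cl
Why: Imidazole-mediated silylation of a primary alcohol gives a TBS ether that tolerates the organolithium, the ylide and DDQ used later.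

Step 4
Reactants: 5 4-methoxybenzyl alcohol; 6 2-chloro-N-methoxy-N-methylacetamide
Product: 8 N-methoxy-2-[(4-methoxybenzyl)oxy]-N-methylacetamide, via sodium 4-methoxybenzyl oxide 7 (not isolated)
Conditions: NaH, THF, 0 °C; then 6, Bu4NI (cat.), 0 °C → rt
Reagents that add atoms: none
Why: Williamson etherification: the alkoxide displaces chloride at the carbonyl-activated CH2 faster than it attacks the poorly electrophilic Weinreb amide carbonyl, giving the PMB-glycolic Weinreb amide in one step.

Step 5
Reactants: 4 {[3-(allyloxy)-4-bromobenzyl]oxy}(tert-butyl)dimethylsilane; 8 N-methoxy-2-[(4-methoxybenzyl)oxy]-N-methylacetamide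
Product: 11 1-[2-(allyloxy)-4-({[tert-butyl(dimethyl)silyl]oxy}methyl)phenyl]-2-[(4-methoxybenzyl)oxy]ethan-1-one, via aryllithium 9 (not isolated), via lithium hemiaminal adduct 10 (not isolated)
Conditions: n-BuLi (1.05 equiv), THF, −78 °C; then 8, −78 → 0 °C; H2O
Reagents that add atoms: none
Why: Bromine–lithium exchange at −78 °C should outrun attack of n-BuLi on the allyl ether or cyclisation of the aryllithium onto the allyl group, and the Weinreb ketone synthesis stops at the chelated tetrahedral adduct 10, which releases the ketone only on hydrolysis.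

Step 6
Reactants: 11 1-[2-(allyloxy)-4-({[tert-butyl(dimethyl)silyl]oxy}methyl)phenyl]-2-[(4-methoxybenzyl)oxy]ethan-1-one
Product: 13 (R)-2-[2-(allyloxy)-4-({[tert-butyl(dimethyl)silyl]oxy}methyl)phenyl]-2-{[(4-methoxybenzyl)oxy]methyl}oxirane, via sulfoxonium betaine 12 (not isolated)
Conditions: Me3S(O)I, NaH, THF (ylide preformed, 1.2 equiv, added slowly); LaLi3[(R)-1,1'-binaphthalene-2,2'-diolate]3 (10 mol%, from La(O-i-Pr)3, (R)-BINOL and n-BuLi), [2,4,6-(MeO)3C6H2]3P=O (10 mol%), 5 Å MS, THF, rt
Reagents that add atoms: trimethylsulfoxonium iodide, C[S+](C)(C)=O.[I-]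
Why: The ylide carbon adds to the lanthanum-bound carbonyl of 11 (C8–C9) to give betaine 12, whose alkoxide displaces dimethyl sulfoxide from C9 in a 3-exo-tet closure (O–C9) that forms the oxirane; this is the Corey–Chaykovsky epoxidation in its lanthanum–lithium binaphthoxide-catalysed asymmetric form, known for aryl and alkyl methyl ketones. The one new stereocentre, C8, is fixed in the C–C bond-forming addition, where the chiral binaphthoxide pocket (lanthanum as Lewis acid for the ketone, lithium binaphthoxide ordering the ylide, the phosphine oxide tightening the assembly) exposes one carbonyl face. Only face selectivity is needed, and the substrate offers a clear size difference: the ortho-allyloxyaryl group plays the large and the CH2OPMB arm the small substituent, as aryl and methyl do in the parent reaction. Methylene transfer should win over enolisation because the ylide is a weak base and there is only one α-CH2, and the α-oxygen raises carbonyl electrophilicity to offset the steric drag of the ortho substituent. The allyl, TBS and PMB ethers are inert to the ylide, slow ylide addition keeps the uncatalysed racemic pathway down, and ring expansion to an oxetane is avoided at room temperature with a small excess of ylide.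

Step 7
Reactants: 13 (R)-2-[2-(allyloxy)-4-({[tert-butyl(dimethyl)silyl]oxy}methyl)phenyl]-2-{[(4-methoxybenzyl)oxy]methyl}oxirane
Product: 14 {3-(allyloxy)-4-[(R)-2-{[(4-methoxybenzyl)oxy]methyl}oxiran-2-yl]phenyl}methanol
Conditions: Bu4NF, THF, 0 °C
Reagents that add atoms: none
Why: Fluoride-driven desilylation frees the C7 alcohol while no ester is yet present and C10 is still a PMB ether, so no alkoxide sits next to the oxirane and a Payne rearrangement, which would invert C8, cannot occur.

Step 8
Reactants: 14 {3-(allyloxy)-4-[(R)-2-{[(4-methoxybenzyl)oxy]methyl}oxiran-2-yl]phenyl}methanol; 15 (R)-2-methylbutanoic acid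
Product: 16 3-(allyloxy)-4-[(R)-2-{[(4-methoxybenzyl)oxy]methyl}oxiran-2-yl]benzyl (R)-2-methylbutanoate
Conditions: EDC·HCl, DMAP (cat.), CH2Cl2, 0 °C → rt
Reagents that add atoms: none
Why: Steglich esterification acylates the primary benzylic alcohol under near-neutral conditions, and because no acid chloride or ketene is involved the α-stereocentre of the (R)-acid should be retained.

Step 9
Reactants: 16 3-(allyloxy)-4-[(R)-2-{[(4-methoxybenzyl)oxy]methyl}oxiran-2-yl]benzyl (R)-2-methylbutanoate
Product: 17 3-(allyloxy)-4-[(S)-2-(hydroxymethyl)oxiran-2-yl]benzyl (R)-2-methylbutanoate (same spatial arrangement at C8; the descriptor changes only because the ring CH2 now outranks CH2OH)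
Conditions: DDQ, CH2Cl2/pH 7 phosphate buffer (KH2PO4/Na2HPO4), 0 °C
Reagents that add atoms: none
Why: Oxidative PMB cleavage: DDQ abstracts hydride from the electron-rich p-methoxybenzylic position and water hydrolyses the oxocarbenium ion to release the C10 alcohol, while the buffer neutralises the acidic hydroquinone to protect the benzylic oxirane, and the less electron-rich aryl allyl ether and benzylic ester are not oxidised.

Step 10
Reactants: 17 3-(allyloxy)-4-[(S)-2-(hydroxymethyl)oxiran-2-yl]benzyl (R)-2-methylbutanoate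
Product: 18 4-[(R)-2-(acetoxymethyl)oxiran-2-yl]-3-(allyloxy)benzyl (R)-2-methylbutanoate
Conditions: Ac2O, pyridine, DMAP (cat.), CH2Cl2, 0 °C
Reagents that add atoms: acetic anhydride, CC(=O)OC(C)=O
Why: DMAP-catalysed acetylation under a weak amine base esterifies the C10 alcohol without forming an alkoxide, so the oxirane should neither open nor undergo Payne inversion.

Step 11
Reactants: 18 4-[(R)-2-(acetoxymethyl)oxiran-2-yl]-3-(allyloxy)benzyl (R)-2-methylbutanoate
Product: 19 4-[(R)-2-(acetoxymethyl)oxiran-2-yl]-3-hydroxybenzyl (R)-2-methylbutanoate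
Conditions: Pd(PPh3)4 (5 mol%), N-methylaniline (3 equiv), THF, rt; rapid filtration through neutral silica, used at once
Reagents that add atoms: none
Why: Tsuji–Trost deallylation: Pd(PPh3)4 (zerovalent palladium) ionises the allyl aryl ether to a π-allyl complex and the weakly basic N-methylaniline takes up the allyl group, so under these neutral conditions the alkyl esters and the aryl-substituted oxirane should not react.

Step 12
Reactants: 19 4-[(R)-2-(acetoxymethyl)oxiran-2-yl]-3-hydroxybenzyl (R)-2-methylbutanoate; 20 angelic acid [(Z)-2-methylbut-2-enoic acid]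
Product: 22 2-[(R)-2-(acetoxymethyl)oxiran-2-yl]-5-({[(R)-2-methylbutanoyl]oxy}methyl)phenyl (Z)-2-methylbut-2-enoate (target), via angelic 2,4,6-trichlorobenzoic anhydride 21 (not isolated)
Conditions: 20, 2,4,6-Cl3C6H2COCl, Et3N, toluene, rt; then 19, Et3N, 0 °C → rt (no DMAP)
Reagents that add atoms: none
Why: Yamaguchi-type mixed-anhydride acylation without a nucleophilic catalyst: the phenoxide attacks the unhindered angeloyl carbonyl of 21, and with no DMAP to add reversibly to the enoate the Z geometry of the angelate should be kept.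

**Compound list**

1 | methyl 4-bromo-3-hydroxybenzoate | COC(=O)c1ccc(Br)c(O)c1 | starting material
2 | methyl 3-(allyloxy)-4-bromobenzoate | C=CCOc1cc(C(=O)OC)ccc1Br | intermediate
3 | [3-(allyloxy)-4-bromophenyl]methanol | C=CCOc1cc(CO)ccc1Br | intermediate
4 | {[3-(allyloxy)-4-bromobenzyl]oxy}(tert-butyl)dimethylsilane | C=CCOc1cc(CO[Si](C)(C)C(C)(C)C)ccc1Br | intermediate
5 | 4-methoxybenzyl alcohol | COc1ccc(CO)cc1 | starting material
6 | 2-chloro-N-methoxy-N-methylacetamide | CON(C)C(=O)CCl | starting material
7 | sodium 4-methoxybenzyl oxide | COc1ccc(C[O-])cc1.[Na+] | intermediate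
8 | N-methoxy-2-[(4-methoxybenzyl)oxy]-N-methylacetamide | CON(C)C(=O)COCc1ccc(OC)cc1 | intermediate
9 | [2-(allyloxy)-4-({[tert-butyl(dimethyl)silyl]oxy}methyl)phenyl]lithium | C=CCOc1cc(CO[Si](C)(C)C(C)(C)C)ccc1[Li] | intermediate
10 | lithium alkoxide of the tetrahedral adduct of 9 with 8 (C8 bears aryl, OLi, CH2OPMB and N(OMe)Me; racemic) | C=CCOc1cc(CO[Si](C)(C)C(C)(C)C)ccc1C(O[Li])(COCc1ccc(OC)cc1)N(C)OC | intermediate
11 | 1-[2-(allyloxy)-4-({[tert-butyl(dimethyl)silyl]oxy}methyl)phenyl]-2-[(4-methoxybenzyl)oxy]ethan-1-one | C=CCOc1cc(CO[Si](C)(C)C(C)(C)C)ccc1C(=O)COCc1ccc(OC)cc1 | intermediate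
12 | sulfoxonium betaine: C8 alkoxide bearing aryl, CH2OPMB and CH2S(O)Me2(+); C8 arranged as in 13 (descriptor S, since CH2S outranks CH2O) | C=CCOc1cc(CO[Si](C)(C)C(C)(C)C)ccc1[C@]([O-])(COCc1ccc(OC)cc1)C[S+](C)(C)=O | intermediate
13 | (R)-2-[2-(allyloxy)-4-({[tert-butyl(dimethyl)silyl]oxy}methyl)phenyl]-2-{[(4-methoxybenzyl)oxy]methyl}oxirane | C=CCOc1cc(CO[Si](C)(C)C(C)(C)C)ccc1[C@]1(COCc2ccc(OC)cc2)CO1 | intermediate
14 | {3-(allyloxy)-4-[(R)-2-{[(4-methoxybenzyl)oxy]methyl}oxiran-2-yl]phenyl}methanol | C=CCOc1cc(CO)ccc1[C@]1(COCc2ccc(OC)cc2)CO1 | intermediate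
15 | (R)-2-methylbutanoic acid | CC[C@@H](C)C(=O)O | starting material
16 | 3-(allyloxy)-4-[(R)-2-{[(4-methoxybenzyl)oxy]methyl}oxiran-2-yl]benzyl (R)-2-methylbutanoate | C=CCOc1cc(COC(=O)[C@H](C)CC)ccc1[C@]1(COCc2ccc(OC)cc2)CO1 | intermediate
17 | 3-(allyloxy)-4-[(S)-2-(hydroxymethyl)oxiran-2-yl]benzyl (R)-2-methylbutanoate | C=CCOc1cc(COC(=O)[C@H](C)CC)ccc1[C@]1(CO)CO1 | intermediate
18 | 4-[(R)-2-(acetoxymethyl)oxiran-2-yl]-3-(allyloxy)benzyl (R)-2-methylbutanoate | C=CCOc1cc(COC(=O)[C@H](C)CC)ccc1[C@]1(COC(C)=O)CO1 | intermediate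
19 | 4-[(R)-2-(acetoxymethyl)oxiran-2-yl]-3-hydroxybenzyl (R)-2-methylbutanoate | Oc1cc(COC(=O)[C@H](C)CC)ccc1[C@]1(COC(C)=O)CO1 | intermediate
20 | angelic acid, (Z)-2-methylbut-2-enoic acid | C/C=C(/C)C(=O)O | starting material
21 | (Z)-2-methylbut-2-enoic 2,4,6-trichlorobenzoic anhydride | C/C=C(/C)C(=O)OC(=O)c1c(Cl)cc(Cl)cc1Cl | intermediate
22 | 2-[(R)-2-(acetoxymethyl)oxiran-2-yl]-5-({[(R)-2-methylbutanoyl]oxy}methyl)phenyl (Z)-2-methylbut-2-enoate | C/C=C(/C)C(=O)Oc1cc(COC(=O)[C@H](C)CC)ccc1[C@]1(COC(C)=O)CO1 | target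

**Step count**

Total: 12 steps. Longest linear sequence: 11 steps (steps 1–3 and 5–12 from compound 1; step 4 is a one-step side branch).

**Steps most likely to fail**

1. Step 6. The risk is poor facial discrimination (the α-alkoxy, ortho-substituted ketone may bind differently from a methyl ketone), competition from the uncatalysed racemic ylide addition, or slow addition at the hindered carbonyl. The fallback sets out from ketone 11 and uses known chemistry:
   - Wittig methylenation (Ph3PCH3Br, KO-t-Bu, THF, 0 °C) should give the 2-aryl allyl PMB ether F1.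
   - Buffered DDQ should remove the PMB group to give the 2-arylprop-2-en-1-ol F2.
   - Sharpless asymmetric epoxidation (Ti(O-i-Pr)4, L-(+)-diethyl tartrate, t-BuOOH, 4 Å MS, CH2Cl2, −20 °C) is directed by the allylic hydroxyl, so it ignores the allyl ether alkene; by the Sharpless mnemonic it should give the (S)-epoxy alcohol F3, with C8 arranged as in 17.
   - Acetylation (Ac2O, pyridine) should give the C10 acetate F4, and Bu4NF buffered with AcOH should give the benzylic alcohol F5.
   - Esterification of F5 with 15 (EDC·HCl, DMAP) comes back to the route at compound 18.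

2. Step 11. The risk is that the newly freed ortho-hydroxyl opens the oxirane (ionisation at benzylic C8 towards a quinone-methide-type species, or attack on C9), which would also erode the C8 configuration. The fallback sets out from 18 and avoids the free phenol: Pd(PPh3)4 with Bu3SnH (1.05 equiv, CH2Cl2, rt) cleaves the allyl ether by hydrostannolysis to the tributylstannyl aryl ether F6. Once the hydride is consumed, F6 is O-acylated in the same flask by preformed mixed anhydride 21, and the route is rejoined at target 22.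

3. Step 12. The risk is Z → E isomerisation of the angeloyl unit (to the tiglate) during basic acylation, or acylation slow enough for the sensitive phenol to degrade. The fallback sets out from 19 and builds the Z alkene after acylation: coupling with 2-[bis(2,2,2-trifluoroethoxy)phosphoryl]propanoic acid (DCC, CH2Cl2, 0 °C) should give the aryl 2-phosphonopropanoate F7. Still–Gennari olefination of F7 with acetaldehyde (KN(SiMe3)2, 18-crown-6, THF, −78 °C) should then form the Z-trisubstituted enoate and arrive at target 22.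

**Further compounds**

F1 | step 6 | {[3-(allyloxy)-4-(3-[(4-methoxybenzyl)oxy]prop-1-en-2-yl)benzyl]oxy}(tert-butyl)dimethylsilane | C=CCOc1cc(CO[Si](C)(C)C(C)(C)C)ccc1C(=C)COCc1ccc(OC)cc1
F2 | step 6 | 2-[2-(allyloxy)-4-({[tert-butyl(dimethyl)silyl]oxy}methyl)phenyl]prop-2-en-1-ol | C=CCOc1cc(CO[Si](C)(C)C(C)(C)C)ccc1C(=C)CO
F3 | step 6 | {(S)-2-[2-(allyloxy)-4-({[tert-butyl(dimethyl)silyl]oxy}methyl)phenyl]oxiran-2-yl}methanol | C=CCOc1cc(CO[Si](C)(C)C(C)(C)C)ccc1[C@]1(CO)CO1
F4 | step 6 | {(R)-2-[2-(allyloxy)-4-({[tert-butyl(dimethyl)silyl]oxy}methyl)phenyl]oxiran-2-yl}methyl acetate | C=CCOc1cc(CO[Si](C)(C)C(C)(C)C)ccc1[C@]1(COC(C)=O)CO1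
F5 | step 6 | {(R)-2-[2-(allyloxy)-4-(hydroxymethyl)phenyl]oxiran-2-yl}methyl acetate | C=CCOc1cc(CO)ccc1[C@]1(COC(C)=O)CO1
F6 | step 11 | 4-[(R)-2-(acetoxymethyl)oxiran-2-yl]-3-[(tributylstannyl)oxy]benzyl (R)-2-methylbutanoate | CCCC[Sn](CCCC)(CCCC)Oc1cc(COC(=O)[C@H](C)CC)ccc1[C@]1(COC(C)=O)CO1
F7 | step 12 | 2-[(R)-2-(acetoxymethyl)oxiran-2-yl]-5-({[(R)-2-methylbutanoyl]oxy}methyl)phenyl 2-[bis(2,2,2-trifluoroethoxy)phosphoryl]propanoate (mixture at the phosphonate α-carbon) | CC(C(=O)Oc1cc(COC(=O)[C@H](C)CC)ccc1[C@]1(COC(C)=O)CO1)P(=O)(OCC(F)(F)F)OCC(F)(F)F
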